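Abbreviations used throughout: TBS = tert-butyldimethylsilyl; ArB = the protected ring B unit 3,4-bis(tert-butyldimethylsilyloxy)-2-methoxy-5-(2-methylbut-3-en-2-yl)phenyl. Chroman numbering (O1, C2, C3, C4, C4a, C5–C8, C8a) and primed ring B locants are used.

## The problem

The target is an isoflavan: ring A is fused to the pyran ring C, and ring B sits on C3, the only stereocentre (S). No other stereogenic element exists to relay from, so C3 has to be set by an external controller, best while it is α to a carbonyl group and then moved out of reach of enolisation. Ring B is pentasubstituted, with a contiguous 2'-OMe, 3'-OH, 4'-OH array whose three oxygens must be told apart and a 1,1-dimethylallyl group at C5' next to the 4'-hydroxyl. The free catechol is easily oxidised. The monosubstituted alkene rules out any hydrogenation once it is present. A phenol ortho to a 1,1-dimethylallyl group cyclises to a dihydrobenzofuran under strong acid, so the last unmasking can be neither reductive nor strongly acidic. Ring A carries one hydroxyl at C7, and O1 sits on C8a, meta to that hydroxyl and ortho to C4a, the carbon that bears C4. Ring A is therefore a para-alkylphenol with an ether oxygen on the carbon next to the alkyl group, which is exactly what a para-quinol offers: its β-carbons are the positions meta to the original hydroxyl, and conjugate addition followed by loss of water returns the arene with the C–O bond in place.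

## Retrosynthesis

24 to 23. The two O–Si bonds of the ring B catechol are cut last. Silyl ethers are preferred to benzyl ethers (hydrogenolysis would reduce the vinyl group) and to acetals (acid would endanger the ortho-hydroxy 1,1-dimethylallyl unit). The precursor 23 differs only by the masks, and the forward step asks for nothing more than fluoride at low temperature.

23 to 21 (key cut). The O1–C8a aryl ether bond is cut and water is added back across C4a–C8a, which turns ring A into the para-quinol 21 carrying a free primary hydroxyl on the side chain. The neighbouring cuts are weaker here: O1–C2 would need ring A as a resorcinol with its two oxygens differentiated, and a metal-catalysed C–O coupling would need a halogen on ring A. The quinol cut lets ring A come from an unadorned para-substituted phenol and lets the side chain deliver its own oxygen. The precursor has lost ring C. The forward reaction must make conjugate addition of the hydroxyl faster than any acid-induced skeletal shift of the quinol.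

21 to 19. Removing the C4a oxygen returns the phenol 19, a plain 2,3-diarylpropanol. Forward, an oxidant must dearomatise the single free phenol without touching the fully masked ring B or the vinyl group.

19 to 18 to 14 + 16. The C3–C4 bond is cut, after the primary alcohol is traced back to an acyl oxazolidinone. This cut places the future C3 α to an imide carbonyl and next to ring B, where enolisation is easy and a benzylic bromide is an ideal partner. Cutting C3–C1' (an arylation) or C2–C3 (a hydroxymethylation) offers no comparably reliable stereocontrol. The pieces are the arylacetyl imide 14 and the bromide 16, itself one step from 15. Forward, the auxiliary must direct the alkylation, and the hydride cleavage must also free the ring A phenol, so that 18 needs no separate deprotection.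

14 to 11 + 12, and 11 to 8 through 10 and 9. The N–acyl bond is cut to the acid 11 and the auxiliary 12, and one carbon is then removed from the side chain to reach the benzaldehyde 8. The aldehyde is kept this far because it is the group that differentiates the ring B oxygens at the start. The forward homologation must tolerate aryl silyl ethers, which excludes strongly basic hydrolyses.

8 to 7 to 6. After removing the silyl groups, the C5'–C(quaternary) bond is cut by reversing a [3,3] shift, which moves the five-carbon unit back onto O4' as a prenyl ether in 6. Direct C-prenylation would give the linear isomer and poor regiocontrol, whereas the sigmatropic route inverts the allyl unit and can only go to C5', the one free ortho position. Forward, the rearrangement must stop at the ortho-(1,1-dimethylallyl)phenol.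

6 to 4 + 5, and 4 to 3 to 2 to 1. The remaining cuts are O–C bonds. The formyl group of 1 orders the three hydroxyls: O2 is hydrogen-bonded and least nucleophilic, O4 is para to the carbonyl and most acidic. Protecting O3 and O4 together, methylating O2 and releasing the pair gives 4, in which the O4 acidity directs the prenyl group from 5. Forward, each alkylation relies on these intrinsic differences and not on statistical selectivity.

## Roads not taken

Alternative 1: The cut removes C3 and ring B from the pyran ring by breaking C2–C3 and C3–C4. This leaves 6-(tert-butyldimethylsilyloxy)benzofuran A2 and an arylchlorocarbene released from the 3-aryl-3-chlorodiazirine A3. In the forward step the carbene cyclopropanates the furan C2=C3 bond, and the adduct opens with loss of chloride to the 3-arylchromenylium chloride A1.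
- Merits: two flat, easily made fragments are joined in one step and the ring A oxygen pattern comes with the benzofuran. This is the most convergent of the four plans.
- Weak points: A1 has no stereocentre, so C3 must be created afterwards by reduction. An enantioselective hydrogenation of the derived isoflavene, with an ortho-substituted ring B, would have to carry the whole stereochemical burden. Because a hydrogenation is needed, A1 cannot carry the vinyl group. It has a benzyl ether at O4' and nothing at C5', so debenzylation, O-prenylation and the Claisen rearrangement would follow on the finished isoflavan. The chlorodiazirine of so electron-rich an arene is also uncertain to prepare.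
- Comparison: Alternative 1 reaches the bicyclic skeleton in fewer steps, and the chosen plan cannot match that. The chosen plan sets against it a stereocentre fixed by an auxiliary before ring C exists, and an alkene installed early with no reductive step after it.

Alternative 2: The cut is C3–C4 plus O1–C2, a [4+2] union of an ortho-quinone methide with the enolate of the ring B arylacetic acid 11. The methide is released by base from 5-(tert-butyldimethylsilyloxy)-2-[(4-methylphenyl)sulfonylmethyl]phenol A5. The acid is activated as a mixed anhydride and bound to a chiral isothiourea as an ammonium enolate. The product is the (S)-3-aryl-7-silyloxychroman-2-one A4.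
- Merits: ring C and the stereocentre arise together under catalyst control, from the same acid 11 that the chosen route uses. No auxiliary has to be attached and removed.
- Weak points: in A4 the stereocentre is both benzylic and α to a lactone carbonyl, so it is prone to racemise under the basic conditions that generate the methide. A methide with an unsubstituted CH2 terminus tends to oligomerise. Carbonate base threatens aryl silyl ethers. The C2 carbonyl still has to go, by reduction to the diol and re-closure or by lactol deoxygenation, so ring C is in effect made twice.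
- Comparison: Alternative 2 is shorter from 11 to a ring C-closed compound, but the saving is largely spent on removing the carbonyl. The chosen plan has diastereomers that can be separated at 18 and a stereocentre that is never α to a carbonyl after step 13.

Alternative 3: The cut is C4–C4a plus O1–C2, a [3+3] union of resorcinol A8 with the 2-arylpropenal A7, which is one α-methylenation away from aldehyde 10. Under a chiral primary amine salt, C4 of A8 adds to the CH2 terminus of A7, the enamine is protonated at C3 under catalyst control, and the ortho hydroxyl closes the lactol, giving the (3S)-3-arylchroman-2,7-diol A6. Deoxygenation of the lactol would give 23 directly.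
- Merits: this is the shortest road, about three steps from 10 to 23 against six in the chosen route, and ring A is bought complete.
- Weak points: the stereocentre comes from enantioselective protonation of an enamine bearing a bulky, ortho-substituted, electron-rich aryl group. The product A6 is a masked α-aryl aldehyde that can re-enter the same enamine and lose its configuration. A8 can react at C2 as well as C4, or twice. The lactol deoxygenation calls for a silane with a strong acid, in the presence of the vinyl group and the silyl ethers.
- Comparison: Alternative 3 is clearly better in step count. The chosen plan accepts the extra steps for a stereocentre installed under stoichiometric, well-understood control and carried as a non-enolisable centre through every later step.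

Key step: step 15

Remark: intermediate 22 is expected as a mixture of the two cis-fused ring-fusion isomers. Both converge on 23, so C4a and C8a are left undefined in its SMILES.

## Route

Step 1
Reactants: 1 2,3,4-trihydroxybenzaldehyde
Product: 2 3,4-bis(benzyloxy)-2-hydroxybenzaldehyde
Conditions: BnBr (2.05 equiv), K2CO3, DMF, rt, N2
Reagents that add atoms: benzyl bromide, BrCc1ccccc1
Why: Williamson etherification; the 2-hydroxyl is held in a hydrogen bond to the formyl oxygen and is the least nucleophilic, so two equivalents of halide should take O4 (para to the formyl group, most acidic) and then O3.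

Step 2
Reactants: 2 3,4-bis(benzyloxy)-2-hydroxybenzaldehyde
Product: 3 3,4-bis(benzyloxy)-2-methoxybenzaldehyde
Conditions: MeI, K2CO3, DMF, 50 °C
Reagents that add atoms: iodomethane, CI
Why: Williamson methylation of the one remaining, chelated phenol, which yields to excess halide and gentle warming once no other hydroxyl competes.

Step 3
Reactants: 3 3,4-bis(benzyloxy)-2-methoxybenzaldehyde
Product: 4 3,4-dihydroxy-2-methoxybenzaldehyde
Conditions: H2 (1 atm), Pd/C, EtOAc, rt
Reagents that add atoms: none
Why: Hydrogenolysis of aryl benzyl ethers, placed here because no alkene is yet present; the electron-rich aldehyde should be reduced far more slowly than the benzyl ethers are cleaved.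

Step 4
Reactants: 4 3,4-dihydroxy-2-methoxybenzaldehyde; 5 1-bromo-3-methylbut-2-ene (prenyl bromide)
Product: 6 3-hydroxy-2-methoxy-4-[(3-methylbut-2-en-1-yl)oxy]benzaldehyde
Conditions: NaHCO3, DMF, 40 °C, N2
Reagents that add atoms: none
Why: Regioselective Williamson etherification; the 4-hydroxyl is para to the formyl group and is the only one that hydrogen carbonate ionises to a useful extent, as in the mono-alkylation of 3,4-dihydroxybenzaldehydes.

Step 5
Reactants: 6 3-hydroxy-2-methoxy-4-[(3-methylbut-2-en-1-yl)oxy]benzaldehyde
Product: 7 3,4-dihydroxy-2-methoxy-5-(2-methylbut-3-en-2-yl)benzaldehyde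
Conditions: PhNEt2, 190 °C, sealed tube, Ar
Reagents that add atoms: none
Why: Aromatic Claisen rearrangement; C5 is the only unsubstituted ortho position, the [3,3] shift delivers the allyl unit inverted as the 1,1-dimethylallyl group, and the basic solvent suppresses acid-catalysed ring closure of the product.

Step 6
Reactants: 7 3,4-dihydroxy-2-methoxy-5-(2-methylbut-3-en-2-yl)benzaldehyde
Product: 8 3,4-bis(tert-butyldimethylsilyloxy)-2-methoxy-5-(2-methylbut-3-en-2-yl)benzaldehyde (ArB–CHO)
Conditions: TBSOTf (2.6 equiv), 2,6-lutidine, CH2Cl2, 0 °C → rt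
Reagents that add atoms: tert-butyldimethylsilyl trifluoromethanesulfonate, CC(C)(C)[Si](C)(C)OS(=O)(=O)C(F)(F)F
Why: Silylation of phenols; the silyl triflate is chosen because O4 is flanked by the tertiary alkyl group and by O3, and neither the aldehyde (no α-hydrogen) nor the alkene reacts with it.

Step 7
Reactants: 8 ArB–CHO
Product: 9 1-ArB-2-methoxyethene (E/Z mixture)
Conditions: MeOCH2PPh3Cl, KN(SiMe3)2, THF, 0 °C; then 8, 0 °C → rt
Reagents that add atoms: (methoxymethyl)triphenylphosphonium chloride, COC[P+](c1ccccc1)(c1ccccc1)c1ccccc1.[Cl-]
Why: Wittig olefination with the methoxymethylene ylide, the first half of a standard one-carbon homologation; aryl silyl ethers tolerate the non-nucleophilic amide base and the ylide.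

Step 8
Reactants: 9 1-ArB-2-methoxyethene
Product: 10 2-ArB-acetaldehyde
Conditions: 1 M HCl (aq), THF, 40 °C
Reagents that add atoms: water, O
Why: Acid hydrolysis of an enol ether by C-protonation and collapse of the hemiacetal; the doubly flanked aryl silyl ethers and the unactivated terminal alkene should withstand dilute acid, and the sensitive aldehyde is to be oxidised without storage.

Step 9
Reactants: 10 2-ArB-acetaldehyde
Product: 11 2-ArB-acetic acid
Conditions: NaClO2, NaH2PO4, 2-methyl-2-butene, t-BuOH/H2O, 0 °C → rt
Reagents that add atoms: sodium chlorite, [Na+].[O-]Cl=O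
Why: Pinnick oxidation; the scavenger alkene removes HOCl before it can reach the vinyl group or the electron-rich ring, and the buffered medium leaves the silyl ethers intact.

Step 10
Reactants: 11 2-ArB-acetic acid; 12 (S)-4-benzyl-2-oxazolidinone
Product: 14 (4S)-4-benzyl-3-(2-ArB-acetyl)-1,3-oxazolidin-2-one, via mixed pivalic anhydride 13 (not isolated)
Conditions: PivCl, Et3N, THF, −20 °C; then LiCl, 12, −20 °C → rt
Reagents that add atoms: none
Why: N-acylation of the oxazolidinone through a mixed anhydride under LiCl/Et3N activation, which avoids both an acid chloride and a strongly basic metalated auxiliary.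

Step 11
Reactants: 15 4-methylphenyl acetate
Product: 16 4-(bromomethyl)phenyl acetate
Conditions: NBS, AIBN (cat.), PhCF3, 80 °C
Reagents that add atoms: N-bromosuccinimide, O=C1CCC(=O)N1Br
Why: Wohl–Ziegler benzylic bromination; the acetoxy group deactivates the ring toward electrophilic bromination, so the radical pathway at the methyl group should dominate.

Step 12
Reactants: 14 (4S)-4-benzyl-3-(2-ArB-acetyl)-1,3-oxazolidin-2-one; 16 4-(bromomethyl)phenyl acetate
Product: 18 (4S)-3-[(2S)-3-(4-acetoxyphenyl)-2-ArB-propanoyl]-4-benzyl-1,3-oxazolidin-2-one, via sodium Z-enolate 17 (not isolated)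
Conditions: NaN(SiMe3)2, THF, −78 °C; then 16 (2.5 equiv), −78 → −45 °C
Reagents that add atoms: none
Why: Evans alkylation; the chelated Z-enolate is attacked by the benzylic bromide on the face away from the benzyl group of the (S)-auxiliary, which sets the new centre as S (carbonyl > aryl > CH2Ar > H), and benzylic bromides alkylate at −78 °C, below the temperature at which an imide enolate should attack an aryl acetate.

Step 13
Reactants: 18 (4S)-3-[(2S)-3-(4-acetoxyphenyl)-2-ArB-propanoyl]-4-benzyl-1,3-oxazolidin-2-one
Product: 19 4-[(2S)-2-ArB-3-hydroxypropyl]phenol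
Conditions: LiBH4, MeOH (2 equiv), THF, 0 °C → rt
Reagents that add atoms: none
Why: Reductive cleavage of the N-acyloxazolidinone to the primary alcohol with concurrent reduction of the aryl acetate to the phenol; from here the stereocentre is no longer α to a carbonyl and cannot epimerise.

Step 14
Reactants: 19 4-[(2S)-2-ArB-3-hydroxypropyl]phenol
Product: 21 4-hydroxy-4-[(2S)-2-ArB-3-hydroxypropyl]cyclohexa-2,5-dien-1-one, via para-peroxyquinol 20 (not isolated)
Conditions: KHSO5 (as 2KHSO5·KHSO4·K2SO4), NaHCO3, CH3CN/H2O, rt; then Na2S2O3 (aq)
Reagents that add atoms: potassium peroxymonosulfate, [K+].[O-]S(=O)(=O)OO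
Why: Oxidative dearomatisation of a para-alkylphenol by singlet oxygen released from buffered peroxymonosulfate, giving the para-hydroperoxide that thiosulfate reduces to the para-quinol; ring B has no free hydroxyl and the vinyl group has no allylic hydrogen, so neither is a substrate, and any 22 formed early converges in step 15.

Step 15
Reactants: 21 4-hydroxy-4-[(2S)-2-ArB-3-hydroxypropyl]cyclohexa-2,5-dien-1-one
Product: 23 (3S)-3-ArB-3,4-dihydro-2H-chromen-7-ol, via bicyclic hydroxy enone 22 (not isolated)
Conditions: TsOH·H2O (0.2 equiv), CH2Cl2, 0 °C → rt; then 40 °C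
Reagents that add atoms: none
Why: Catalytic acid activates the cross-conjugated dienone, and the primary hydroxyl, held three carbons from the carbinol carbon, adds to a β-carbon in a 6-exo-trig oxa-Michael closure that forms O1–C8a and the pyran ring (22). Enolisation of the remaining ketone, acid-assisted loss of the tertiary, doubly allylic hydroxyl from C4a and loss of the C8a proton then restore the benzene ring as the 7-hydroxychroman. Each half has close precedent, namely the oxa-Michael cyclisation of hydroxyalkyl para-quinols and the dehydrative aromatisation of the resulting 4-hydroxycyclohexenones; here they are run one after the other in the same flask. No new stereocentre survives, since C4a and C8a of 22 become trigonal again, and C3 has no acidifying neighbour, so it is carried through unchanged. Regiochemistry needs no control, because the two β-carbons of the dienone lead to the same chroman with O1 meta to the C7 hydroxyl. The selectivity that matters is conjugate addition against the acid-induced 1,2-alkyl shift of the quinol; the intramolecular six-ring closure needs only a catalytic amount of a moderately strong acid near room temperature, where that shift should be slow. The silyl ethers, the methyl ether and the vinyl group of the fully masked ring B should be inert to catalytic TsOH in a non-nucleophilic solvent.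

Step 16
Reactants: 23 (3S)-3-ArB-3,4-dihydro-2H-chromen-7-ol
Product: 24 (3S)-3-[3,4-dihydroxy-2-methoxy-5-(2-methylbut-3-en-2-yl)phenyl]-3,4-dihydro-2H-chromen-7-ol (target)
Conditions: Bu4NF, AcOH, THF, 0 °C, Ar
Reagents that add atoms: none
Why: Fluoride cleavage of aryl silyl ethers, buffered with acetic acid so that the catechol is not left as an oxidisable phenoxide; the alkene and the C3 centre are untouched.

## Compound list

1 | 2,3,4-trihydroxybenzaldehyde | O=Cc1ccc(O)c(O)c1O | starting material
2 | 3,4-bis(benzyloxy)-2-hydroxybenzaldehyde | O=Cc1ccc(OCc2ccccc2)c(OCc2ccccc2)c1O | intermediate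
3 | 3,4-bis(benzyloxy)-2-methoxybenzaldehyde | COc1c(C=O)ccc(OCc2ccccc2)c1OCc1ccccc1 | intermediate
4 | 3,4-dihydroxy-2-methoxybenzaldehyde | COc1c(C=O)ccc(O)c1O | intermediate
5 | 1-bromo-3-methylbut-2-ene (prenyl bromide) | CC(C)=CCBr | starting material
6 | 3-hydroxy-2-methoxy-4-[(3-methylbut-2-en-1-yl)oxy]benzaldehyde | COc1c(C=O)ccc(OCC=C(C)C)c1O | intermediate
7 | 3,4-dihydroxy-2-methoxy-5-(2-methylbut-3-en-2-yl)benzaldehyde | C=CC(C)(C)c1cc(C=O)c(OC)c(O)c1O | intermediate
8 | 3,4-bis(tert-butyldimethylsilyloxy)-2-methoxy-5-(2-methylbut-3-en-2-yl)benzaldehyde (ArB–CHO) | C=CC(C)(C)c1cc(C=O)c(OC)c(O[Si](C)(C)C(C)(C)C)c1O[Si](C)(C)C(C)(C)C | intermediate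
9 | 1-ArB-2-methoxyethene, E/Z mixture | C=CC(C)(C)c1cc(C=COC)c(OC)c(O[Si](C)(C)C(C)(C)C)c1O[Si](C)(C)C(C)(C)C | intermediate
10 | 2-ArB-acetaldehyde | C=CC(C)(C)c1cc(CC=O)c(OC)c(O[Si](C)(C)C(C)(C)C)c1O[Si](C)(C)C(C)(C)C | intermediate
11 | 2-ArB-acetic acid | C=CC(C)(C)c1cc(CC(=O)O)c(OC)c(O[Si](C)(C)C(C)(C)C)c1O[Si](C)(C)C(C)(C)C | intermediate
12 | (S)-4-benzyl-2-oxazolidinone | O=C1N[C@@H](Cc2ccccc2)CO1 | starting material
13 | 2-ArB-acetic pivalic anhydride | C=CC(C)(C)c1cc(CC(=O)OC(=O)C(C)(C)C)c(OC)c(O[Si](C)(C)C(C)(C)C)c1O[Si](C)(C)C(C)(C)C | intermediate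
14 | (4S)-4-benzyl-3-(2-ArB-acetyl)-1,3-oxazolidin-2-one | C=CC(C)(C)c1cc(CC(=O)N2[C@@H](Cc3ccccc3)COC2=O)c(OC)c(O[Si](C)(C)C(C)(C)C)c1O[Si](C)(C)C(C)(C)C | intermediate
15 | 4-methylphenyl acetate | CC(=O)Oc1ccc(C)cc1 | starting material
16 | 4-(bromomethyl)phenyl acetate | CC(=O)Oc1ccc(CBr)cc1 | intermediate
17 | sodium (Z)-enolate of 14 | C=CC(C)(C)c1cc(/C=C(\[O-])N2[C@@H](Cc3ccccc3)COC2=O)c(OC)c(O[Si](C)(C)C(C)(C)C)c1O[Si](C)(C)C(C)(C)C.[Na+] | intermediate
18 | (4S)-3-[(2S)-3-(4-acetoxyphenyl)-2-ArB-propanoyl]-4-benzyl-1,3-oxazolidin-2-one | C=CC(C)(C)c1cc([C@H](Cc2ccc(OC(C)=O)cc2)C(=O)N2[C@@H](Cc3ccccc3)COC2=O)c(OC)c(O[Si](C)(C)C(C)(C)C)c1O[Si](C)(C)C(C)(C)C | intermediate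
19 | 4-[(2S)-2-ArB-3-hydroxypropyl]phenol | C=CC(C)(C)c1cc([C@H](Cc2ccc(O)cc2)CO)c(OC)c(O[Si](C)(C)C(C)(C)C)c1O[Si](C)(C)C(C)(C)C | intermediate
20 | 4-hydroperoxy-4-[(2S)-2-ArB-3-hydroxypropyl]cyclohexa-2,5-dien-1-one | C=CC(C)(C)c1cc([C@H](CC2(OO)C=CC(=O)C=C2)CO)c(OC)c(O[Si](C)(C)C(C)(C)C)c1O[Si](C)(C)C(C)(C)C | intermediate
21 | 4-hydroxy-4-[(2S)-2-ArB-3-hydroxypropyl]cyclohexa-2,5-dien-1-one | C=CC(C)(C)c1cc([C@H](CC2(O)C=CC(=O)C=C2)CO)c(OC)c(O[Si](C)(C)C(C)(C)C)c1O[Si](C)(C)C(C)(C)C | intermediate
22 | (3S)-3-ArB-4a-hydroxy-2,3,4,4a,8,8a-hexahydro-7H-chromen-7-one, mixture of ring-fusion isomers | C=CC(C)(C)c1cc([C@H]2COC3CC(=O)C=CC3(O)C2)c(OC)c(O[Si](C)(C)C(C)(C)C)c1O[Si](C)(C)C(C)(C)C | intermediate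
23 | (3S)-3-ArB-3,4-dihydro-2H-chromen-7-ol | C=CC(C)(C)c1cc([C@H]2COc3cc(O)ccc3C2)c(OC)c(O[Si](C)(C)C(C)(C)C)c1O[Si](C)(C)C(C)(C)C | intermediate
24 | (3S)-3-[3,4-dihydroxy-2-methoxy-5-(2-methylbut-3-en-2-yl)phenyl]-3,4-dihydro-2H-chromen-7-ol | C=CC(C)(C)c1cc([C@H]2COc3cc(O)ccc3C2)c(OC)c(O)c1O | target

## Step count and least certain steps

Total: 16 steps. Longest linear sequence: 15 steps (steps 1–10 and 12–16, from 1 to 24); step 11 is a one-step side branch.

Step 15 (key step). The most likely failure is that the acid-induced 1,2-alkyl shift of the quinol competes with conjugate addition, or that the sequence stalls at the hydroxy enone because the addition is reversible and ionisation of the tertiary hydroxyl is sluggish under acid mild enough to spare the quinol. The fallback separates the two events and removes the acid. Setting out from 21, a catalytic amount of DBU in CH2Cl2 should bring about the oxa-Michael addition, and the bicyclic hydroxy enone 22 is isolated. Its tertiary hydroxyl is then removed by syn-elimination with the Burgess reagent in toluene at 50 °C. This should give (3S)-3-ArB-2,3,4,8-tetrahydro-7H-chromen-7-one F1, the keto tautomer of the product, which enolises to 23, where the route is rejoined.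

Step 14. Oxidation may spill over onto the electron-rich ring B, or conversion may stay incomplete because the lipophilic bis-silyl substrate is poorly available in the aqueous phase where the short-lived oxidant is generated. The fallback gives up the quinol and makes the same O1–C8a bond by aryl etherification. Commercial 3-bromo-4-methylphenol is silylated (TBSCl, imidazole) to (3-bromo-4-methylphenoxy)(tert-butyl)dimethylsilane F2 and brominated with NBS to [3-bromo-4-(bromomethyl)phenoxy](tert-butyl)dimethylsilane F3. Setting out from 14, enolate 17 is alkylated with F3 to (4S)-4-benzyl-3-[(2S)-3-[2-bromo-4-(tert-butyldimethylsilyloxy)phenyl]-2-ArB-propanoyl]-1,3-oxazolidin-2-one F4. LiBH4 gives (2S)-3-[2-bromo-4-(tert-butyldimethylsilyloxy)phenyl]-2-ArB-propan-1-ol F5. Pd(OAc)2 (divalent palladium, reduced in the flask to the zerovalent catalyst) with 2-(di-tert-butylphosphino)-1,1'-binaphthyl and Cs2CO3 in toluene at 70 °C closes the ring to (3S)-7-(tert-butyldimethylsilyloxy)-3-ArB-3,4-dihydro-2H-chromene F6. Bu4NF/AcOH then removes all three silyl groups and the route is rejoined at 24.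

Step 12. Acyl transfer from the aryl acetate to the enolate may consume the nucleophile and release a phenoxide that expels bromide, so that conversion to 18 falls short. The fallback replaces the ester by an ether that an enolate cannot attack. Commercial 4-(allyloxy)benzaldehyde is reduced (NaBH4) to [4-(prop-2-en-1-yloxy)phenyl]methanol F7 and converted with PBr3 to 1-(bromomethyl)-4-(prop-2-en-1-yloxy)benzene F8. Setting out from 14, enolate 17 is alkylated with F8 to (4S)-3-[(2S)-3-[4-(allyloxy)phenyl]-2-ArB-propanoyl]-4-benzyl-1,3-oxazolidin-2-one F9. LiBH4 gives (2S)-3-[4-(allyloxy)phenyl]-2-ArB-propan-1-ol F10. Pd(PPh3)4 (zerovalent palladium) with morpholine in THF removes the O-allyl group; the C-bound 1,1-dimethylallyl group has no leaving group and is inert. The route is rejoined at 19.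

Step 5. At the temperature needed, the ortho-(1,1-dimethylallyl)phenol may rearrange further by hydrogen transfer from its neighbouring hydroxyl to the alkene (the abnormal Claisen pathway), close to a dihydrobenzofuran, or lose the prenyl group as isoprene. The fallback captures the phenol as it forms. Setting out from 6, heating in Ac2O with NaOAc and PhNEt2 first gives 3-acetoxy-2-methoxy-4-[(3-methylbut-2-en-1-yl)oxy]benzaldehyde F11. This rearranges, and the new hydroxyl is acetylated at once to 3,4-diacetoxy-2-methoxy-5-(2-methylbut-3-en-2-yl)benzaldehyde F12, which is isolated. K2CO3 in MeOH then frees both phenols and the route is rejoined at 7.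

## Further compounds

F1 | step 15 | (3S)-3-ArB-2,3,4,8-tetrahydro-7H-chromen-7-one | C=CC(C)(C)c1cc([C@H]2COC3=C(C=CC(=O)C3)C2)c(OC)c(O[Si](C)(C)C(C)(C)C)c1O[Si](C)(C)C(C)(C)C
F2 | step 14 | (3-bromo-4-methylphenoxy)(tert-butyl)dimethylsilane | Cc1ccc(O[Si](C)(C)C(C)(C)C)cc1Br
F3 | step 14 | [3-bromo-4-(bromomethyl)phenoxy](tert-butyl)dimethylsilane | BrCc1ccc(O[Si](C)(C)C(C)(C)C)cc1Br
F4 | step 14 | (4S)-4-benzyl-3-[(2S)-3-[2-bromo-4-(tert-butyldimethylsilyloxy)phenyl]-2-ArB-propanoyl]-1,3-oxazolidin-2-one | C=CC(C)(C)c1cc([C@H](Cc2ccc(O[Si](C)(C)C(C)(C)C)cc2Br)C(=O)N2[C@@H](Cc3ccccc3)COC2=O)c(OC)c(O[Si](C)(C)C(C)(C)C)c1O[Si](C)(C)C(C)(C)C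
F5 | step 14 | (2S)-3-[2-bromo-4-(tert-butyldimethylsilyloxy)phenyl]-2-ArB-propan-1-ol | C=CC(C)(C)c1cc([C@H](Cc2ccc(O[Si](C)(C)C(C)(C)C)cc2Br)CO)c(OC)c(O[Si](C)(C)C(C)(C)C)c1O[Si](C)(C)C(C)(C)C
F6 | step 14 | (3S)-7-(tert-butyldimethylsilyloxy)-3-ArB-3,4-dihydro-2H-chromene | C=CC(C)(C)c1cc([C@H]2COc3cc(O[Si](C)(C)C(C)(C)C)ccc3C2)c(OC)c(O[Si](C)(C)C(C)(C)C)c1O[Si](C)(C)C(C)(C)C
F7 | step 12 | [4-(prop-2-en-1-yloxy)phenyl]methanol | C=CCOc1ccc(CO)cc1
F8 | step 12 | 1-(bromomethyl)-4-(prop-2-en-1-yloxy)benzene | C=CCOc1ccc(CBr)cc1
F9 | step 12 | (4S)-3-[(2S)-3-[4-(allyloxy)phenyl]-2-ArB-propanoyl]-4-benzyl-1,3-oxazolidin-2-one | C=CC(C)(C)c1cc([C@H](Cc2ccc(OCC=C)cc2)C(=O)N2[C@@H](Cc3ccccc3)COC2=O)c(OC)c(O[Si](C)(C)C(C)(C)C)c1O[Si](C)(C)C(C)(C)C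
F10 | step 12 | (2S)-3-[4-(allyloxy)phenyl]-2-ArB-propan-1-ol | C=CC(C)(C)c1cc([C@H](Cc2ccc(OCC=C)cc2)CO)c(OC)c(O[Si](C)(C)C(C)(C)C)c1O[Si](C)(C)C(C)(C)C
F11 | step 5 | 3-acetoxy-2-methoxy-4-[(3-methylbut-2-en-1-yl)oxy]benzaldehyde | COc1c(C=O)ccc(OCC=C(C)C)c1OC(C)=O
F12 | step 5 | 3,4-diacetoxy-2-methoxy-5-(2-methylbut-3-en-2-yl)benzaldehyde | C=CC(C)(C)c1cc(C=O)c(OC)c(OC(C)=O)c1OC(C)=O
A1 | alternative 1 | 3-[4-benzyloxy-3-(tert-butyldimethylsilyloxy)-2-methoxyphenyl]-7-(tert-butyldimethylsilyloxy)chromenylium chloride | [Cl-].COc1c(-c2c[o+]c3cc(O[Si](C)(C)C(C)(C)C)ccc3c2)ccc(OCc2ccccc2)c1O[Si](C)(C)C(C)(C)C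
A2 | alternative 1 | 6-(tert-butyldimethylsilyloxy)benzofuran | CC(C)(C)[Si](C)(C)Oc1ccc2ccoc2c1
A3 | alternative 1 | 3-[4-benzyloxy-3-(tert-butyldimethylsilyloxy)-2-methoxyphenyl]-3-chloro-3H-diazirine | COc1c(C2(Cl)N=N2)ccc(OCc2ccccc2)c1O[Si](C)(C)C(C)(C)C
A4 | alternative 2 | (3S)-3-ArB-7-(tert-butyldimethylsilyloxy)chroman-2-one | C=CC(C)(C)c1cc([C@H]2C(=O)Oc3cc(O[Si](C)(C)C(C)(C)C)ccc3C2)c(OC)c(O[Si](C)(C)C(C)(C)C)c1O[Si](C)(C)C(C)(C)C
A5 | alternative 2 | 5-(tert-butyldimethylsilyloxy)-2-[(4-methylphenyl)sulfonylmethyl]phenol | Cc1ccc(S(=O)(=O)Cc2ccc(O[Si](C)(C)C(C)(C)C)cc2O)cc1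
A6 | alternative 3 | (3S)-3-ArB-chroman-2,7-diol, mixture of C2 anomers | C=CC(C)(C)c1cc([C@H]2C(O)Oc3cc(O)ccc3C2)c(OC)c(O[Si](C)(C)C(C)(C)C)c1O[Si](C)(C)C(C)(C)C
A7 | alternative 3 | 2-ArB-prop-2-enal | C=CC(C)(C)c1cc(C(=C)C=O)c(OC)c(O[Si](C)(C)C(C)(C)C)c1O[Si](C)(C)C(C)(C)C
A8 | alternative 3 | resorcinol | Oc1cccc(O)c1
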